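**Retrosynthetic overview**

1. The last bonds are C3–C4 (alkenylzinc addition to a C4 aldehyde), C15–C19 (acid-catalysed SN1 allylic alkylation that closes the cyclopentanone ring of the 2-oxabicyclo[2.2.1]heptane across a pre-formed δ-lactone) and C14–C15 (west alkenylcerium added to a C15 methyl ketone).
2. The strategy rests on the cyclobutane C5–C6–C11–C12, fused along C6–C11 to the cyclohexadiene C6–C11, whose carbon C12 carries one exocyclic carbon, C13. A Wolff contraction of a cyclopentanone fused at C6–C11 (C13 ketone, C12 diazo) leaves exactly this pattern, with C13 as an ester that is then grown into C13(CH3)=C14.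
3. The diazo hydrindadienone comes from a Diels–Alder reaction of a 1-silyloxydiene (C7–C10) with an (R)-4,4-disubstituted 2-methylcyclopentenone (C5 set by chiral bicyclic-lactam alkylation), silanol loss and diazo transfer at C12.
4. The east half comes from an Evans β-keto imide anti aldol (C16, C21), ozonolysis and lactonisation.
5. Ring order: cyclopentenone, then cyclohexene/cyclohexadiene, then cyclobutane by contraction; δ-lactone, then the bridged lactone last.

Key step: step 9

Remark: atom labels C1–C21 (O17 is the ring oxygen) follow the target backbone in SMILES order and are used for all intermediates; the C4 oxygen is carried as a triisopropylsilyl (TIPS) ether instead of a tert-butyldimethylsilyl ether, because it must survive Lewis and Brønsted acid and should shield one face in the Diels–Alder step.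

**Route**

Step 1
Reactants: 1 (R)-valinol; 2 4-oxohexanoic acid
Product: 3 (3R,7aS)-7a-ethyl-3-isopropyl bicyclic lactam
Conditions: toluene, reflux, Dean–Stark
Reagents that add atoms: none
Why: Condensation of the amino alcohol with the γ-keto acid (N,O-ketal lactam formation under thermodynamic control) should give one cis diastereomer, with the angular ethyl group on the face of the isopropyl group.

Step 2
Reactants: 3
Product: 5 C6-methylated lactam (C6 epimer mixture), via lithium enolate 4 (not isolated)
Conditions: LiN(i-Pr)2, THF, −78 °C; MeI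
Reagents that add atoms: iodomethane, CI
Why: Amide enolate alkylation; the C6 configuration is irrelevant because the centre is planarised again in step 3.

Step 3
Reactants: 5
Product: 7 (3R,6S,7aS)-6-methyl-6-(TIPS-oxymethyl) lactam, via lithium enolate 6 (not isolated)
Conditions: LiN(i-Pr)2, THF, −78 °C; i-Pr3SiOCH2Cl, −78 → −20 °C
Reagents that add atoms: (triisopropylsiloxy)methyl chloride, ClCO[Si](C(C)C)(C(C)C)C(C)C
Why: Second enolate alkylation of the cup-shaped bicyclic lactam with an α-chloro ether; the electrophile should enter on the endo face, opposite the angular ethyl and the isopropyl group, which sets the quaternary carbon (later C5) with the methyl group exo.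

Step 4
Reactants: 7
Product: 10 (R)-2,4-dimethyl-4-(TIPS-oxymethyl)cyclopent-2-en-1-one, via carbinolamine 8 (not isolated), via keto aldehyde 9 (not isolated)
Conditions: NaAlH2(OCH2CH2OMe)2, toluene, −20 °C → rt; then Bu4N(H2PO4) (1 M aq), EtOH, 80 °C; then KOH (cat.), EtOH, rt
Reagents that add atoms: water, O
Why: Partial hydride reduction of the lactam, hydrolytic release of the 1,4-keto aldehyde and intramolecular aldol condensation (only the ethyl-ketone CH2 can close a five-membered ring) should give the enone with the quaternary centre untouched.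

Step 5
Reactants: 11 (E)-2-methylpent-2-enal
Product: 12 (1E,3E)-1-(tert-butyldimethylsilyloxy)-2-methylpenta-1,3-diene
Conditions: t-BuMe2SiOTf, Et3N, Et2O, 0 °C → rt
Reagents that add atoms: tert-butyldimethylsilyl triflate, CC(C)(C)[Si](C)(C)OS(=O)(=O)C(F)(F)F
Why: O-silylation of the s-trans enal followed by γ-deprotonation (silyl dienol ether formation) places the oxygen and the C4 methyl both "outside", the geometry a Diels–Alder diene needs.

Step 6
Reactants: 10; 12
Product: 13 cis-fused Diels–Alder adduct (mixture at C7 and C10)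
Conditions: AlBr3/AlMe3 (10:1, 0.3 equiv), toluene/CH2Cl2, −20 → 0 °C
Reagents that add atoms: none
Why: Lewis acid-catalysed Diels–Alder reaction of a hindered enone with a 1-silyloxydiene; the oxygenated terminus C10 bonds to the α-carbon C11 and C7 to the β-carbon C6 (ortho rule), suprafacial addition makes the C6/C11 fusion cis, and the diene should approach the face of the C5 methyl, away from CH2OTIPS, which sets C6 and C11 relative to C5.

Step 7
Reactants: 13
Product: 14 (3R,3aS,7aS)-hydrindadienone
Conditions: camphorsulfonic acid (0.3 equiv), toluene, 80 °C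
Reagents that add atoms: none
Why: Acid-induced E1 1,4-elimination of silanol: ionisation of the allylic C10–O bond gives a C8–C10 allyl cation whose only β-hydrogen is on C7 (C11 is quaternary), so the C7=C8–C9=C10 diene should form and the C7/C10 stereocentres are erased.

Step 8
Reactants: 14
Product: 17 cis-fused α-diazo hydrindadienone, via lithium enolate 15 (not isolated), via trifluoroacetyl ketone 16 (not isolated)
Conditions: LiN(SiMe3)2, THF, −78 °C; CF3CO2CH2CF3; then 4-AcNHC6H4SO2N3, Et3N, H2O (1 equiv), MeCN, rt; aq NH4Cl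
Reagents that add atoms: 4-acetamidobenzenesulfonyl azide, CC(=O)Nc1ccc(cc1)S(=O)(=O)N=[N+]=[N-]
Why: Deacylative (Regitz-type) diazo transfer through the activated trifluoroacetyl ketone; C12 is the only enolisable position because C11 is quaternary.

Step 9
Reactants: 17
Product: 20 C12 methyl ester of the bicyclo[4.2.0]octadiene, via cyclobutylidene ketene 18 (not isolated), via C12-epimeric ester 19 (not isolated)
Conditions: hν (450 nm LEDs), degassed MeOH/THF (4:1), 20 °C; then NaOMe (0.3 equiv), 50 °C
Reagents that add atoms: methanol, CO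
Why: Excitation of the n→π* band of the diazo ketone (locked s-Z in the ring) expels N2 and, in concert, C11 shifts from the carbonyl carbon C13 to C12 with retention, so that the C11–C12 bond and the cyclobutane appear as the cyclopentanone contracts and C13 leaves the ring as ketene 18; methanol adds to the ketene and the ester enol is protonated at C12. The closest known reaction is the photochemical Wolff ring contraction of cyclic 2-diazo ketones to cycloalkanecarboxylates, visible-light versions included. The four-membered ring is closed not by a cyclisation but by this 1,2-shift (the ring C5–C6–C11–C13–C12 contracts to C5–C6–C11–C12), and the strain is paid for by loss of N2. C5, C6 and C11 pass through unchanged; the new stereocentre C12 is governed by C5 and C11, since sodium methoxide should equilibrate the ester to the epimer with CO2Me on the face of the C5 methyl, away from CH2OTIPS and the angular C11 methyl, as the target requires. The step needs chemoselective excitation and clean migration: 450 nm light is absorbed only by the diazo ketone (the cyclohexadiene absorbs in the ultraviolet), C12 has no hydrogen-bearing neighbour for a 1,2-hydride shift, C11 is the only group on C13 that can migrate, and methanol as solvent captures the ketene at once.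

Step 10
Reactants: 20
Product: 21 C13 primary alcohol
Conditions: i-Bu2AlH, CH2Cl2, −78 → 0 °C
Reagents that add atoms: none
Why: Hydride reduction of the ester to the primary alcohol; silyl ether and diene are inert.

Step 11
Reactants: 21
Product: 22 C13 aldehyde
Conditions: Dess–Martin periodinane, CH2Cl2, 0 °C → rt
Reagents that add atoms: none
Why: Dess–Martin oxidation under neutral conditions leaves the cyclohexadiene and the silyl ether untouched.

Step 12
Reactants: 22
Product: 23 terminal alkyne C12–C13≡C14H
Conditions: MeC(O)C(N2)P(O)(OMe)2, K2CO3, MeOH, 0 °C → rt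
Reagents that add atoms: dimethyl (1-diazo-2-oxopropyl)phosphonate, COP(=O)(OC)C(=[N+]=[N-])C(C)=O
Why: Seyferth–Gilbert homologation with the Ohira–Bestmann reagent adds C14; the basic medium equilibrates the aldehyde at C12 once more before homologation, again toward C13 on the face of the C5 methyl.

Step 13
Reactants: 23
Product: 25 (E)-alkenyl iodide C12–C13(CH3)=C14H–I, via alkenylalane 24 (not isolated)
Conditions: AlMe3, Cp2ZrCl2 (0.25 equiv), CH2Cl2, 0 °C → rt; then I2, THF, −30 °C
Reagents that add atoms: trimethylaluminium, C[Al](C)C; iodine, II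
Why: Zirconium-catalysed carboalumination (Negishi) adds methyl to C13 and aluminium to C14 in a syn fashion, and iodinolysis with retention gives the alkene with C12 trans to iodine, the geometry of the target.

Step 14
Reactants: 26 (S)-4-benzyl-3-propionyloxazolidin-2-one; 27 propanal
Product: 29 (2S,3R) syn aldol imide, via (Z)-dibutylboron enolate 28 (not isolated)
Conditions: Bu2BOTf, i-Pr2NEt, CH2Cl2, 0 °C; 27, −78 → 0 °C; H2O2, MeOH, pH 7 buffer
Reagents that add atoms: none
Why: Evans syn aldol through a Zimmerman–Traxler chair sets the methyl-bearing carbon (later C19) as (S).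

Step 15
Reactants: 29
Product: 30 (S)-4-benzyl-3-[(S)-2-methyl-3-oxopentanoyl]oxazolidin-2-one
Conditions: Dess–Martin periodinane, CH2Cl2, 0 °C → rt
Reagents that add atoms: none
Why: Dess–Martin oxidation to the β-keto imide, whose α-stereocentre does not enolise because of allylic strain with the imide.

Step 16
Reactants: 30; 31 methacrolein
Product: 33 (2S,4R,5S) anti,anti aldol adduct, via (E)-dicyclohexylboron enolate 32 (not isolated)
Conditions: Cy2BCl, EtNMe2, Et2O, 0 °C; 31, −78 °C; H2O2, MeOH, pH 7 buffer
Reagents that add atoms: none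
Why: Anti aldol of the (E)-enol borinate of the ethyl ketone; the α-stereocentre of the β-keto imide directs the face (2,4-anti, 4,5-anti), which should set C21 as (R) and C16 as (S).

Step 17
Reactants: 33
Product: 35 (2S,4R,5S) acyloin (C15 methyl ketone), via ozonide 34 (not isolated)
Conditions: O3, CH2Cl2, −78 °C; Me2S
Reagents that add atoms: ozone, [O-][O+]=O
Why: Ozonolysis of the 1,1-disubstituted alkene; the β-keto imide is not enolised, so only the C=C bond reacts.

Step 18
Reactants: 35
Product: 36 (5R,6S)-6-acetyl-3,5-dimethyloxane-2,4-dione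
Conditions: Et3N, DMAP (cat.), CH2Cl2, 0 °C → rt
Reagents that add atoms: none
Why: Lactonisation (6-exo-trig acyl transfer from the imide to the C16 hydroxyl) expels the oxazolidinone; the 5,6-trans arrangement formed is also the thermodynamically preferred one.

Step 19
Reactants: 25; 36
Product: 40 tertiary allylic alcohol at C15 (C15/C19 epimer mixture), via alkenyllithium 37 (not isolated), via alkenylcerium dichloride 38 (not isolated), via sodium enolate 39 (not isolated)
Conditions: 25, t-BuLi (2 equiv), Et2O, −78 °C; CeCl3, THF, −78 °C; then 39 [36, NaN(SiMe3)2, THF, −78 °C], −78 → −40 °C; aq NH4Cl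
Reagents that add atoms: none
Why: Iodine–lithium exchange with retention of alkene geometry, transmetalation to the less basic organocerium, and 1,2-addition to the only free ketone (the β-keto lactone is masked as its enolate) should form the C14–C15 bond.

Step 20
Reactants: 40
Product: 41 TIPS ether of the complete bicyclic core (C4 as CH2OTIPS)
Conditions: camphorsulfonic acid (0.1 equiv), 4 Å MS, CH2Cl2, −20 → 0 °C
Reagents that add atoms: none
Why: Brønsted acid-catalysed SN1 allylic alkylation of a 1,3-dicarbonyl by a tertiary allylic alcohol: ionisation gives the C13–C15 allyl cation, the enol carbon C19 attacks C15 (5-exo) on the only face the C16 tether allows (fixing C19), allylic strain should place the C15 methyl next to O17 and the alkenyl arm over the C20–C21 bridge (fixing C15), the bulky C12 stays "outside" so the (E) alkene is kept, and any O-alkylation is reversible under the same acid.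

Step 21
Reactants: 41
Product: 42 C4 primary alcohol
Conditions: Bu4NF, AcOH (1:1), THF, rt
Reagents that add atoms: none
Why: Fluoride desilylation; the acetic acid buffer protects the keto lactone from base.

Step 22
Reactants: 42
Product: 43 C4 aldehyde
Conditions: Dess–Martin periodinane, CH2Cl2, 0 °C → rt
Reagents that add atoms: none
Why: Dess–Martin oxidation of the neopentyl alcohol; the α-carbon C5 is quaternary and cannot epimerise.

Step 23
Reactants: 43; 44 but-2-yne
Product: 47 shimalactone B, via alkenylborane 45 (not isolated), via alkenylzinc 46 (not isolated)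
Conditions: 44, Cy2BH (from BH3·SMe2 and cyclohexene), toluene, 0 °C → rt; ZnMe2, −78 °C; (+)-3-exo-morpholinoisoborneol (10 mol%); 43, −30 → 0 °C; aq NH4Cl
Reagents that add atoms: none
Why: Syn hydroboration of the alkyne, boron-to-zinc exchange and amino alcohol-catalysed asymmetric alkenylzinc addition, which is aldehyde-selective in the presence of the ketone and lactone; the ligand antipode chosen delivers to the Re face of C4 (it is the enantiomer of the one that gives (S)-1-phenylpropan-1-ol from benzaldehyde and ZnEt2), which should give (4R), and the substrate's own bias is small because the C6 and C12 branches of C5 are nearly alike.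

**Compound list**

1 | (R)-valinol | CC(C)[C@@H](N)CO | starting material
2 | 4-oxohexanoic acid | CCC(=O)CCC(=O)O | starting material
3 | (3R,7aS)-7a-ethyl-3-isopropyltetrahydropyrrolo[2,1-b]oxazol-5(6H)-one | CC[C@]12CCC(=O)N1[C@H](C(C)C)CO2 | intermediate
4 | lithium enolate of 3 | CC[C@]12CC=C(O[Li])N1[C@H](C(C)C)CO2 | intermediate (not isolated)
5 | 6-methyl derivative of 3 (C6 epimers) | CC[C@]12CC(C)C(=O)N1[C@H](C(C)C)CO2 | intermediate
6 | lithium enolate of 5 | CC[C@]12CC(C)=C(O[Li])N1[C@H](C(C)C)CO2 | intermediate (not isolated)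
7 | (3R,6S,7aS)-7a-ethyl-3-isopropyl-6-methyl-6-[(triisopropylsilyloxy)methyl] lactam | CC[C@]12C[C@@](C)(CO[Si](C(C)C)(C(C)C)C(C)C)C(=O)N1[C@H](C(C)C)CO2 | intermediate
8 | carbinolamine from 7 (C5–OH, epimers) | CC[C@]12C[C@@](C)(CO[Si](C(C)C)(C(C)C)C(C)C)C(O)N1[C@H](C(C)C)CO2 | intermediate (not isolated)
9 | (S)-2-methyl-4-oxo-2-[(triisopropylsilyloxy)methyl]hexanal | O=C[C@](C)(CO[Si](C(C)C)(C(C)C)C(C)C)CC(=O)CC | intermediate (not isolated)
10 | (R)-2,4-dimethyl-4-[(triisopropylsilyloxy)methyl]cyclopent-2-en-1-one | C[C@]1(CO[Si](C(C)C)(C(C)C)C(C)C)C=C(C)C(=O)C1 | intermediate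
11 | (E)-2-methylpent-2-enal | CC/C=C(\C)C=O | starting material
12 | (1E,3E)-1-(tert-butyldimethylsilyloxy)-2-methylpenta-1,3-diene | C/C=C/C(C)=C/O[Si](C)(C)C(C)(C)C | intermediate
13 | cis-fused adduct: 7-(tert-butyldimethylsilyloxy)-3,4,6,7a-tetramethyl-3-[(triisopropylsilyloxy)methyl]-2,3,3a,4,7,7a-hexahydro-1H-inden-1-one; ring-fusion H, angular methyl and CH2OTIPS on one face; epimers at C7/C10 (target labels) | CC(C)[Si](C(C)C)(C(C)C)OC[C@@]1(C)[C@@H]2C(C)C=C(C)C(O[Si](C)(C)C(C)(C)C)[C@]2(C)C(=O)C1 | intermediate
14 | (3R,3aS,7aS)-3,4,6,7a-tetramethyl-3-[(triisopropylsilyloxy)methyl]-2,3,3a,7a-tetrahydro-1H-inden-1-one | CC(C)[Si](C(C)C)(C(C)C)OC[C@@]1(C)[C@@H]2C(C)=CC(C)=C[C@]2(C)C(=O)C1 | intermediate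
15 | lithium enolate of 14 | CC(C)[Si](C(C)C)(C(C)C)OC[C@@]1(C)[C@@H]2C(C)=CC(C)=C[C@]2(C)C(O[Li])=C1 | intermediate (not isolated)
16 | 2-trifluoroacetyl derivative of 14 | CC(C)[Si](C(C)C)(C(C)C)OC[C@@]1(C)[C@@H]2C(C)=CC(C)=C[C@]2(C)C(=O)C1C(=O)C(F)(F)F | intermediate (not isolated)
17 | (3S,3aS,7aS)-2-diazo-3,4,6,7a-tetramethyl-3-[(triisopropylsilyloxy)methyl]-2,3,3a,7a-tetrahydro-1H-inden-1-one (key-step precursor) | CC(C)[Si](C(C)C)(C(C)C)OC[C@@]1(C)[C@@H]2C(C)=CC(C)=C[C@]2(C)C(=O)C1=[N+]=[N-] | intermediate
18 | ketene on C12 of the cis-bicyclo[4.2.0]octadiene | CC(C)[Si](C(C)C)(C(C)C)OC[C@@]1(C)[C@@H]2C(C)=CC(C)=C[C@]2(C)C1=C=O | intermediate (not isolated)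
19 | C12 epimer of 20 (CO2Me on the face of CH2OTIPS) | CC(C)[Si](C(C)C)(C(C)C)OC[C@@]1(C)[C@@H]2C(C)=CC(C)=C[C@]2(C)[C@H]1C(=O)OC | intermediate (not isolated)
20 | methyl ester on C12 of cis-5,7,9,11-tetramethyl-5-[(triisopropylsilyloxy)methyl]bicyclo[4.2.0]octa-7,9-diene (target labels); 6-H, 11-CH3 and CH2OTIPS on one face, CO2Me and 5-CH3 on the other (key-step product) | CC(C)[Si](C(C)C)(C(C)C)OC[C@@]1(C)[C@@H]2C(C)=CC(C)=C[C@]2(C)[C@@H]1C(=O)OC | intermediate
21 | C13 primary alcohol from 20 | CC(C)[Si](C(C)C)(C(C)C)OC[C@@]1(C)[C@@H]2C(C)=CC(C)=C[C@]2(C)[C@@H]1CO | intermediate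
22 | C13 aldehyde | CC(C)[Si](C(C)C)(C(C)C)OC[C@@]1(C)[C@@H]2C(C)=CC(C)=C[C@]2(C)[C@@H]1C=O | intermediate
23 | C12 ethynyl compound (C13≡C14H) | CC(C)[Si](C(C)C)(C(C)C)OC[C@@]1(C)[C@@H]2C(C)=CC(C)=C[C@]2(C)[C@@H]1C#C | intermediate
24 | (E)-alkenyl(dimethyl)alane | CC(C)[Si](C(C)C)(C(C)C)OC[C@@]1(C)[C@@H]2C(C)=CC(C)=C[C@]2(C)[C@@H]1/C(C)=C/[Al](C)C | intermediate (not isolated)
25 | west (E)-alkenyl iodide, C12–C13(CH3)=C14H–I | CC(C)[Si](C(C)C)(C(C)C)OC[C@@]1(C)[C@@H]2C(C)=CC(C)=C[C@]2(C)[C@@H]1/C(C)=C/I | intermediate
26 | (S)-4-benzyl-3-propionyloxazolidin-2-one | CCC(=O)N1[C@@H](Cc2ccccc2)COC1=O | starting material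
27 | propanal | CCC=O | starting material
28 | (Z)-dibutylboron enolate of 26 | C/C=C(\OB(CCCC)CCCC)N1[C@@H](Cc2ccccc2)COC1=O | intermediate (not isolated)
29 | (S)-4-benzyl-3-[(2S,3R)-3-hydroxy-2-methylpentanoyl]oxazolidin-2-one | CC[C@@H](O)[C@H](C)C(=O)N1[C@@H](Cc2ccccc2)COC1=O | intermediate
30 | (S)-4-benzyl-3-[(S)-2-methyl-3-oxopentanoyl]oxazolidin-2-one | CCC(=O)[C@H](C)C(=O)N1[C@@H](Cc2ccccc2)COC1=O | intermediate
31 | methacrolein | CC(=C)C=O | starting material
32 | (E)-dicyclohexylboron enolate of 30 | C/C=C(/OB(C1CCCCC1)C1CCCCC1)[C@H](C)C(=O)N1[C@@H](Cc2ccccc2)COC1=O | intermediate (not isolated)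
33 | (S)-4-benzyl-3-[(2S,4R,5S)-5-hydroxy-2,4,6-trimethyl-3-oxohept-6-enoyl]oxazolidin-2-one | CC(=C)[C@@H](O)[C@@H](C)C(=O)[C@H](C)C(=O)N1[C@@H](Cc2ccccc2)COC1=O | intermediate
34 | 1,2,4-trioxolane (ozonide) of 33 | CC1(OCOO1)[C@@H](O)[C@@H](C)C(=O)[C@H](C)C(=O)N1[C@@H](Cc2ccccc2)COC1=O | intermediate (not isolated)
35 | (S)-4-benzyl-3-[(2S,4R,5S)-5-hydroxy-2,4-dimethyl-3,6-dioxoheptanoyl]oxazolidin-2-one | CC(=O)[C@@H](O)[C@@H](C)C(=O)[C@H](C)C(=O)N1[C@@H](Cc2ccccc2)COC1=O | intermediate
36 | (5R,6S)-6-acetyl-3,5-dimethyloxane-2,4-dione (C3 epimers and enol) | CC(=O)[C@H]1OC(=O)C(C)C(=O)[C@@H]1C | intermediate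
37 | (E)-alkenyllithium from 25 | CC(C)[Si](C(C)C)(C(C)C)OC[C@@]1(C)[C@@H]2C(C)=CC(C)=C[C@]2(C)[C@@H]1/C(C)=C/[Li] | intermediate (not isolated)
38 | (E)-alkenylcerium dichloride | CC(C)[Si](C(C)C)(C(C)C)OC[C@@]1(C)[C@@H]2C(C)=CC(C)=C[C@]2(C)[C@@H]1/C(C)=C/[Ce](Cl)Cl | intermediate (not isolated)
39 | sodium enolate of 36 | CC(=O)[C@H]1OC(=O)C(C)=C([O-])[C@@H]1C.[Na+] | intermediate (not isolated)
40 | union product: tertiary allylic alcohol at C15 carrying the β-keto δ-lactone (C15/C19 epimers) | CC(C)[Si](C(C)C)(C(C)C)OC[C@@]1(C)[C@@H]2C(C)=CC(C)=C[C@]2(C)[C@@H]1/C(C)=C/C(C)(O)[C@H]1OC(=O)C(C)C(=O)[C@@H]1C | intermediate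
41 | complete bicyclic core with C4 as CH2OTIPS (target lacking C1–C3) | CC(C)[Si](C(C)C)(C(C)C)OC[C@@]1(C)[C@@H]2C(C)=CC(C)=C[C@]2(C)[C@@H]1/C(C)=C/[C@]1(C)[C@H]2OC(=O)[C@]1(C)C(=O)[C@@H]2C | intermediate
42 | C4 primary alcohol | OC[C@@]1(C)[C@@H]2C(C)=CC(C)=C[C@]2(C)[C@@H]1/C(C)=C/[C@]1(C)[C@H]2OC(=O)[C@]1(C)C(=O)[C@@H]2C | intermediate
43 | C4 aldehyde | O=C[C@@]1(C)[C@@H]2C(C)=CC(C)=C[C@]2(C)[C@@H]1/C(C)=C/[C@]1(C)[C@H]2OC(=O)[C@]1(C)C(=O)[C@@H]2C | intermediate
44 | but-2-yne | CC#CC | starting material
45 | (Z)-but-2-en-2-yl(dicyclohexyl)borane (boron cis to the vinylic hydrogen) | C/C=C(\C)B(C1CCCCC1)C1CCCCC1 | intermediate (not isolated)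
46 | (E)-but-2-en-2-yl(methyl)zinc | C/C=C(\C)[Zn]C | intermediate (not isolated)
47 | shimalactone B | C/C=C(\C)[C@@H](O)[C@@]1(C)[C@@H]2C(C)=CC(C)=C[C@]2(C)[C@@H]1/C(C)=C/[C@]1(C)[C@H]2OC(=O)[C@]1(C)C(=O)[C@@H]2C | target

**Step count**

Total steps: 23. Longest linear sequence: 17 steps (steps 1–4, 6–13 and 19–23); step 5 and steps 14–18 are side branches.

**Steps most likely to fail**

1. Step 9 (Wolff contraction). The excited diazo ketone or the free carbene may leak into other channels (1,2-shift of a C5 substituent, addition to the diene), and protonation or equilibration at C12 may not favour one epimer strongly enough. Fallback: a quasi-Favorskii (semibenzilic) ring contraction, which moves C11 to C12 through an anionic 1,2-shift instead of a carbene. It sets out from ketone 14: the lithium enolate (LiN(SiMe3)2, THF, −78 °C) would be brominated with N-bromosuccinimide to the C12 bromo ketone F1, and NaOMe in MeOH would add to the C13 carbonyl and drive the shift of C11 with loss of bromide, followed by the same methoxide equilibration. It comes back to the route at ester 20.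

2. Step 6 (Diels–Alder). Both alkene carbons of 10 are hindered, so the cycloaddition may be too slow; the silyl dienol ether may be destroyed by the Lewis acid, and face selectivity against CH2OTIPS may be incomplete. Fallback: exchange the silyloxydiene for a far more nucleophilic aminodiene and drop the Lewis acid. It sets out from 10 and 11: condensation of 11 with diethylamine (K2CO3, 0 °C) would give the dienamine (1E,3E)-N,N-diethyl-2-methylpenta-1,3-dien-1-amine F2; heating F2 with 10 in toluene (80–110 °C) would give the amino adduct F3 by cycloaddition or a Michael–Mannich sequence with the same regiochemistry, and mild acid (silica gel or AcOH) would eliminate diethylamine. It comes back at dienone 14, bypassing 13.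

3. Step 20 (closure of the bridged lactone). The allyl cation may lose a proton to a triene, O-alkylation may not revert, the nucleophile may meet the wrong face of C15, or the acid may protonate the cyclohexadiene next to the cyclobutane. Fallback: replace the free cation by a palladium π-allyl intermediate under neutral conditions (Tsuji–Trost allylic alkylation of the β-keto lactone by the free allylic alcohol, Pd(PPh3)4, zerovalent palladium, THF, 50 °C, the acidic pronucleophile serving as activator). It sets out from 40 and comes back at 41 without any new compound.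

**Further compounds**

F1 | step 9 | C12 bromo ketone: 2-bromo derivative of 14 (C12 epimers) | CC(C)[Si](C(C)C)(C(C)C)OC[C@@]1(C)[C@@H]2C(C)=CC(C)=C[C@]2(C)C(=O)C1Br
F2 | step 6 | (1E,3E)-N,N-diethyl-2-methylpenta-1,3-dien-1-amine | C/C=C/C(C)=C/N(CC)CC
F3 | step 6 | cis-fused diethylamino adduct (C10 amine analogue of 13, epimers at C7/C10) | CC(C)[Si](C(C)C)(C(C)C)OC[C@@]1(C)[C@@H]2C(C)C=C(C)C(N(CC)CC)[C@]2(C)C(=O)C1
F0 | step 20 | none | none
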